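**Retrosynthetic overview**
- The target is split at the O8 ester into a silyl-protected (2R,3R)-epoxy acid (oxirane ring made by Katsuki–Sharpless epoxidation) and an 8-hydroxy α-methylene lactone; the exocyclic methylene comes from the saturated lactone by Mannich methylenation.
- The saturated lactone comes from an acyclic seco ynal and Me2Zn: one nickel-mediated alkylative alkyne–aldehyde coupling forms C5–C6 and C4–C15 and closes the ten-membered ring first; the C6 alkoxide then closes the γ-lactone on the C12 ester in the same flask.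
- Feature used: the lactone carbinol carbon C6 is bonded to the E-trisubstituted C4=C5 alkene of the ten-membered ring, which carries methyl C15 on C4; syn addition of C6 and CH3 across a terminal C4≡C5 alkyne writes this array.
- The seco ynal comes from an Evans syn-aldol (C7, C8), an Arndt–Eistert homologation (C11) and a late oxidation at C6.
- The aldol aldehyde carries the Z C1=C10 alkene (cuprate syn-addition to an ynoate) and C2 (asymmetric allenylboration).

Key step: step 16

Remark: germacrane numbering (C1–C10 ring, C11–C13 lactone arm, C14 and C15 methyls) is used for positions; O8 is carried as a triethylsilyl ether and O6 as a 4-methoxybenzyl ether so that the aldehyde is unmasked last; 4,4-diethoxybut-1-yne and 3-[(4-methoxybenzyl)oxy]propanoic acid are taken as catalogue compounds.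

Step 1
Reactants: 1 4,4-diethoxybut-1-yne
Product: 3 methyl 5,5-diethoxypent-2-ynoate, via lithium acetylide 2 (not isolated)
Conditions: n-BuLi, THF, −78 °C; ClCO2Me, −78 °C to 0 °C
Reagents that add atoms: methyl chloroformate, COC(=O)Cl
Why: Deprotonation of the terminal alkyne and C-acylation of the lithium acetylide with a chloroformate should proceed cleanly because the acetal is inert to base.

Step 2
Reactants: 3 methyl 5,5-diethoxypent-2-ynoate
Product: 4 methyl (2Z)-5,5-diethoxy-3-methylpent-2-enoate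
Conditions: Me2CuLi (from CuI, MeLi), THF, −78 °C; NH4Cl quench at −78 °C
Reagents that add atoms: lithium dimethylcuprate, [Li+].C[Cu-]C
Why: Conjugate syn-carbocupration of the 2-ynoate and protonation of the alkenylcopper at −78 °C place CH3 and H cis, so the CH2 branch ends cis to the ester and the Z C1=C10 geometry is fixed.

Step 3
Reactants: 4 methyl (2Z)-5,5-diethoxy-3-methylpent-2-enoate
Product: 5 (2Z)-5,5-diethoxy-3-methylpent-2-en-1-ol
Conditions: iBu2AlH, CH2Cl2, −78 °C; Rochelle salt work-up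
Reagents that add atoms: none
Why: 1,2-Reduction of a conjugated ester by the aluminium hydride gives the allylic alcohol without touching the acetal or the alkene geometry.

Step 4
Reactants: 5 (2Z)-5,5-diethoxy-3-methylpent-2-en-1-ol
Product: 6 (2Z)-5,5-diethoxy-3-methylpent-2-enal
Conditions: MnO2, CH2Cl2, rt
Reagents that add atoms: none
Why: Allylic oxidation on the MnO2 surface is neutral and should keep the Z geometry, as it does for related Z allylic alcohols.

Step 5
Reactants: 6 (2Z)-5,5-diethoxy-3-methylpent-2-enal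
Product: 7 (4S,5Z)-8,8-diethoxy-6-methyloct-5-en-1-yn-4-ol
Conditions: (−)-Ipc2BOMe, CH2=C=CHMgBr, Et2O, −78 °C to rt; then 6, −78 °C; NaOH, H2O2
Reagents that add atoms: B-allenyldiisopinocampheylborane made in the flask from allenylmagnesium bromide (C=C=C[Mg]Br) and (−)-Ipc2BOMe, C=C=CB([C@@H]1C[C@@H]2C[C@@H](C2(C)C)[C@H]1C)[C@@H]1C[C@@H]2C[C@@H](C2(C)C)[C@H]1C
Why: Asymmetric allenylboration through a closed six-membered transition state (SE2′) gives the homopropargylic alcohol, and the (+)-α-pinene-derived borane should attack the Si face of the enal as in the allyl series, which sets C2 as S.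

Step 6
Reactants: 7 (4S,5Z)-8,8-diethoxy-6-methyloct-5-en-1-yn-4-ol
Product: 8 tert-butyl{[(4S,5Z)-8,8-diethoxy-6-methyloct-5-en-1-yn-4-yl]oxy}dimethylsilane
Conditions: TBSCl, imidazole, DMF, rt
Reagents that add atoms: tert-butyldimethylsilyl chloride, CC(C)(C)[Si](C)(C)Cl
Why: Silylation of the secondary alcohol under basic conditions leaves the acetal intact.

Step 7
Reactants: 8 tert-butyl{[(4S,5Z)-8,8-diethoxy-6-methyloct-5-en-1-yn-4-yl]oxy}dimethylsilane
Product: 10 (3Z,5S)-5-(tert-butyldimethylsilyloxy)-3-methyloct-3-en-7-ynal, via collidinium salt 9 (not isolated)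
Conditions: TESOTf, 2,4,6-collidine, CH2Cl2, 0 °C; then H2O
Reagents that add atoms: water, O
Why: Silyl triflate–collidine acetal cleavage goes through a pyridinium salt that water hydrolyses under non-acidic conditions, so the silyl ether survives and the β,γ-alkene should not move into conjugation.

Step 8
Reactants: 11 3-[(4-methoxybenzyl)oxy]propanoic acid; 12 (4S)-4-benzyl-1,3-oxazolidin-2-one
Product: 14 (4S)-4-benzyl-3-{3-[(4-methoxybenzyl)oxy]propanoyl}-1,3-oxazolidin-2-one, via mixed pivalic anhydride 13 (not isolated)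
Conditions: t-BuCOCl, Et3N, THF, −20 °C; then 12, LiCl, rt
Reagents that add atoms: none
Why: N-Acylation of the oxazolidinone by a mixed pivalic anhydride is the standard mild way to make such imides.

Step 9
Reactants: 14 (4S)-4-benzyl-3-{3-[(4-methoxybenzyl)oxy]propanoyl}-1,3-oxazolidin-2-one; 10 (3Z,5S)-5-(tert-butyldimethylsilyloxy)-3-methyloct-3-en-7-ynal
Product: 16 (4S)-4-benzyl-3-[(2S,3R,5Z,7S)-7-(tert-butyldimethylsilyloxy)-3-hydroxy-2-{[(4-methoxybenzyl)oxy]methyl}-5-methyldec-5-en-9-ynoyl]-1,3-oxazolidin-2-one, via boron enolate 15 (not isolated)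
Conditions: Bu2BOTf, iPr2NEt, CH2Cl2, −78 to 0 °C; fresh 10, −78 °C; pH 7 buffer, MeOH, H2O2
Reagents that add atoms: none
Why: Evans syn-aldol: the Z boron enolate reacts through a Zimmerman–Traxler chair on the face left open by the (S)-benzyl group, which sets C7 and C8 (2S,3R in the acyl chain) in the relative and absolute sense the target needs once the acyl carbon has become C12.

Step 10
Reactants: 16 the aldol adduct
Product: 17 (4S)-4-benzyl-3-[(2S,3R,5Z,7S)-7-(tert-butyldimethylsilyloxy)-2-{[(4-methoxybenzyl)oxy]methyl}-5-methyl-3-(triethylsilyloxy)dec-5-en-9-ynoyl]-1,3-oxazolidin-2-one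
Conditions: TESOTf, 2,6-lutidine, CH2Cl2, −78 °C
Reagents that add atoms: triethylsilyl triflate, CC[Si](CC)(CC)OS(=O)(=O)C(F)(F)F
Why: Fast silylation protects O8 before any γ-ester exists that it could lactonise onto.

Step 11
Reactants: 17 the silylated imide
Product: 18 (2S,3R,5Z,7S)-7-(tert-butyldimethylsilyloxy)-2-{[(4-methoxybenzyl)oxy]methyl}-5-methyl-3-(triethylsilyloxy)dec-5-en-9-ynoic acid
Conditions: LiOH, H2O2, THF/H2O, 0 °C; Na2SO3; HCl to pH 3
Reagents that add atoms: lithium hydroperoxide (from LiOH and H2O2), [Li+].[O-]O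
Why: Hydroperoxide attacks the exocyclic imide carbonyl selectively, so the auxiliary is released without epimerisation or β-elimination.

Step 12
Reactants: 18 the acid
Product: 20 (3S,4R,6Z,8S)-8-(tert-butyldimethylsilyloxy)-1-diazo-3-{[(4-methoxybenzyl)oxy]methyl}-6-methyl-4-(triethylsilyloxy)undec-6-en-10-yn-2-one, via mixed carbonic anhydride 19 (not isolated)
Conditions: i-BuOCOCl, N-methylmorpholine, THF, −20 °C; CH2N2, Et2O, 0 °C
Reagents that add atoms: diazomethane, C=[N+]=[N-]
Why: First half of the Arndt–Eistert homologation: the mixed anhydride acylates diazomethane without disturbing the α-stereocentre.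

Step 13
Reactants: 20 the diazoketone
Product: 22 methyl (3S,4R,6Z,8S)-8-(tert-butyldimethylsilyloxy)-3-{[(4-methoxybenzyl)oxy]methyl}-6-methyl-4-(triethylsilyloxy)undec-6-en-10-ynoate, via ketene 21 (not isolated)
Conditions: hν (>300 nm), MeOH, rt
Reagents that add atoms: methanol, CO
Why: Photochemical Wolff rearrangement moves C7 with retention to the former diazo carbon (now C11) and methanol traps the ketene as the C12 methyl ester; light is used instead of a silver salt because of the terminal alkyne.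

Step 14
Reactants: 22 the homologated ester
Product: 23 methyl (3S,4R,6Z,8S)-8-(tert-butyldimethylsilyloxy)-3-(hydroxymethyl)-6-methyl-4-(triethylsilyloxy)undec-6-en-10-ynoate
Conditions: DDQ, CH2Cl2/pH 7 buffer, 0 °C; crude used at once
Reagents that add atoms: none
Why: Oxidative cleavage of the 4-methoxybenzyl ether is neutral, so the silyl ethers stay and the γ-hydroxy ester meets no acid or base that would close it.

Step 15
Reactants: 23 the primary alcohol
Product: 24 methyl (3R,4R,6Z,8S)-8-(tert-butyldimethylsilyloxy)-3-formyl-6-methyl-4-(triethylsilyloxy)undec-6-en-10-ynoate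
Conditions: Dess–Martin periodinane, NaHCO3, CH2Cl2, 0 °C
Reagents that add atoms: none
Why: Buffered Dess–Martin oxidation gives the α-branched aldehyde without epimerisation at C7 or loss of the β-silyloxy group.

Step 16
Reactants: 24 the seco ynal; 25 dimethylzinc
Product: 27 (3aS,4R,6Z,8S,10E,11aR)-8-(tert-butyldimethylsilyloxy)-6,10-dimethyl-4-(triethylsilyloxy)-3a,4,5,8,9,11a-hexahydrocyclodeca[b]furan-2(3H)-one, via zinc alkoxide 26 (not isolated)
Conditions: Ni(cod)2 (30 mol%), IMes·HCl and KOtBu (30 mol% each), Me2Zn (3 equiv), toluene, syringe-pump addition of 24 (0.002 M), rt; aq NH4Cl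
Reagents that add atoms: dimethylzinc (25), C[Zn]C
Why: Proposed new method: zerovalent nickel carrying the carbene binds the aldehyde and the terminal alkyne of 24 and undergoes oxidative cyclisation to an oxanickelacyclopentene in which C5–C6 is formed; methyl then passes from zinc to nickel and C4–CH3 reductive elimination releases the methylzinc alkoxide 26, so C6 and CH3 add syn across the alkyne and C4=C5 is E. The closest known reactions are the nickel-catalysed alkylative cyclisation of ynals with organozincs (small rings, exo mode) and the nickel–carbene reductive macrocyclisation of terminal ynals with silanes (endo mode, larger rings); an alkylative closure of a ten-membered ring has not been shown. The ten-membered carbocycle closes in the endo mode at the alkyne (10-endo-dig, bond to the terminal carbon C5), which the unhindered CH terminus and the carbene ligand should favour over 9-exo closure at C4, and the lactone then closes by 5-exo-trig attack of the C6 zinc alkoxide on the C12 methyl ester. The new stereocentre C6 is set by the substrate: Felkin–Anh approach past the C7 stereocentre and 1,3-anti induction from the C8 silyloxy group both point to the 6,7-syn/6,8-anti carbinol (6R), which gives the trans-fused lactone. The step needs cyclisation to win over alkyne oligomerisation, intermolecular coupling and direct methyl addition to the aldehyde; high dilution with slow addition, the Z C1=C10 alkene that holds the two chain ends on the same side, and the low uncatalysed reactivity of Me2Zn toward aldehydes should secure this.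

Step 17
Reactants: 27 the saturated lactone
Product: 29 (3aS,4R,6Z,8S,10E,11aR)-8-(tert-butyldimethylsilyloxy)-3-[(dimethylamino)methyl]-6,10-dimethyl-4-(triethylsilyloxy)-3a,4,5,8,9,11a-hexahydrocyclodeca[b]furan-2(3H)-one (C3 epimers), via lithium enolate 28 (not isolated)
Conditions: LiN(iPr)2, THF, −78 °C; CH2=NMe2+ I−, −78 to 0 °C
Reagents that add atoms: Eschenmoser's salt, C=[N+](C)C.[I-]
Why: Mannich reaction of the lactone enolate at C11, which has no β-leaving group, adds the aminomethyl carbon; the C11 configuration does not matter because it is lost in the next step.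

Step 18
Reactants: 29 the Mannich base
Product: 31 (3aS,4R,6Z,8S,10E,11aR)-8-(tert-butyldimethylsilyloxy)-6,10-dimethyl-3-methylidene-4-(triethylsilyloxy)-3a,4,5,8,9,11a-hexahydrocyclodeca[b]furan-2(3H)-one, via ammonium iodide 30 (not isolated)
Conditions: MeI, MeOH, rt; then NaHCO3 (aq), CH2Cl2
Reagents that add atoms: none
Why: Quaternisation followed by base-induced β-elimination of trimethylamine (E1cB) is the standard route to the α-methylene lactone.

Step 19
Reactants: 31 the α-methylene lactone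
Product: 32 (3aR,4R,6Z,8S,10E,11aR)-8-(tert-butyldimethylsilyloxy)-4-hydroxy-6,10-dimethyl-3-methylidene-3a,4,5,8,9,11a-hexahydrocyclodeca[b]furan-2(3H)-one
Conditions: PPTS, MeOH/CH2Cl2, 0 °C
Reagents that add atoms: none
Why: Acid-catalysed methanolysis removes the triethylsilyl ether much faster than the tert-butyldimethylsilyl ether and is too mild to trigger translactonisation to O8.

Step 20
Reactants: 33 (2E)-but-2-enal
Product: 35 (2Z)-2-bromobut-2-enal, via dibromide 34 (not isolated)
Conditions: Br2, CH2Cl2, 0 °C; then Et3N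
Reagents that add atoms: bromine, BrBr
Why: Bromine addition and dehydrobromination give the more stable 2-bromoenal with the formyl group trans to methyl.

Step 21
Reactants: 35 (2Z)-2-bromobut-2-enal
Product: 36 (2Z)-2-bromobut-2-en-1-ol
Conditions: NaBH4, CeCl3·7H2O, MeOH, 0 °C
Reagents that add atoms: none
Why: Luche reduction gives clean 1,2-reduction of the enal.

Step 22
Reactants: 36 (2Z)-2-bromobut-2-en-1-ol
Product: 37 {[(2Z)-2-bromobut-2-en-1-yl]oxy}(tert-butyl)dimethylsilane
Conditions: TBSCl, imidazole, CH2Cl2, rt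
Reagents that add atoms: tert-butyldimethylsilyl chloride, CC(C)(C)[Si](C)(C)Cl
Why: Routine silylation marks the hydroxymethyl arm that is trans to methyl.

Step 23
Reactants: 37 the bromoalkene silyl ether
Product: 39 (2E)-2-{[(tert-butyldimethylsilyl)oxy]methyl}but-2-en-1-ol, via vinyllithium 38 (not isolated)
Conditions: t-BuLi (2 equiv), Et2O, −78 °C; HCHO (from paraformaldehyde), −78 °C; AcOH quench at −78 °C
Reagents that add atoms: formaldehyde, C=O
Why: Bromine–lithium exchange and trapping with formaldehyde go with retention, so the new free hydroxymethyl arm is cis to methyl; the cold acidic quench should prevent silyl migration between the two arms.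

Step 24
Reactants: 39 the allylic alcohol
Product: 40 [(2R,3R)-2-{[(tert-butyldimethylsilyl)oxy]methyl}-3-methyloxiran-2-yl]methanol
Conditions: Ti(OiPr)4 (20 mol%), L-(+)-diethyl tartrate (24 mol%), t-BuOOH, 4 Å MS, CH2Cl2, −20 °C
Reagents that add atoms: tert-butyl hydroperoxide, CC(C)(C)OO
Why: Katsuki–Sharpless epoxidation: L-(+)-tartrate, which gives 2S epoxides of the (S)-glycidol type from simple 2-alken-1-ols, should deliver oxygen to the same face here and set both oxirane centres (the descriptor reads 2R,3R only because the silyloxymethyl arm outranks the carbinol arm).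

Step 25
Reactants: 40 the epoxy alcohol
Product: 41 (2R,3R)-2-{[(tert-butyldimethylsilyl)oxy]methyl}-3-methyloxirane-2-carboxylic acid
Conditions: TEMPO (cat.), PhI(OAc)2, MeCN/H2O, rt
Reagents that add atoms: water, O
Why: Nitroxyl-catalysed oxidation takes the primary alcohol through the aldehyde hydrate to the acid under conditions that spare the epoxide and the silyl ether.

Step 26
Reactants: 41 the epoxy acid; 32 the C8 alcohol
Product: 43 (3aR,4R,6Z,8S,10E,11aR)-8-(tert-butyldimethylsilyloxy)-6,10-dimethyl-3-methylidene-2-oxo-2,3,3a,4,5,8,9,11a-octahydrocyclodeca[b]furan-4-yl (2R,3R)-2-{[(tert-butyldimethylsilyl)oxy]methyl}-3-methyloxirane-2-carboxylate, via mixed anhydride 42 (not isolated)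
Conditions: 2,4,6-Cl3C6H2COCl, Et3N, toluene, rt; then 32, DMAP, rt to 40 °C
Reagents that add atoms: none
Why: Yamaguchi esterification passes the hindered acyl group to DMAP from the mixed anhydride (the aroyl carbonyl is blocked by its two ortho chlorines) and acylates the only free hydroxyl with retention at C8.

Step 27
Reactants: 43 the bis-silyl ether
Product: 44 (3aR,4R,6Z,8S,10E,11aR)-8-hydroxy-6,10-dimethyl-3-methylidene-2-oxo-2,3,3a,4,5,8,9,11a-octahydrocyclodeca[b]furan-4-yl (2R,3R)-2-(hydroxymethyl)-3-methyloxirane-2-carboxylate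
Conditions: HF·pyridine, pyridine, THF, 0 °C to rt
Reagents that add atoms: none
Why: Buffered HF removes both silyl ethers without the basic conditions that would cause Payne rearrangement of the epoxy alcohol or conjugate addition to the methylene lactone.

**Compound list**
1 | 4,4-diethoxybut-1-yne | C#CCC(OCC)OCC | starting material
2 | lithium 4,4-diethoxybut-1-yn-1-ide | [Li]C#CCC(OCC)OCC | intermediate
3 | methyl 5,5-diethoxypent-2-ynoate | COC(=O)C#CCC(OCC)OCC | intermediate
4 | methyl (2Z)-5,5-diethoxy-3-methylpent-2-enoate | COC(=O)/C=C(/C)CC(OCC)OCC | intermediate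
5 | (2Z)-5,5-diethoxy-3-methylpent-2-en-1-ol | OC/C=C(/C)CC(OCC)OCC | intermediate
6 | (2Z)-5,5-diethoxy-3-methylpent-2-enal | O=C/C=C(/C)CC(OCC)OCC | intermediate
7 | (4S,5Z)-8,8-diethoxy-6-methyloct-5-en-1-yn-4-ol | C#CC[C@H](O)/C=C(/C)CC(OCC)OCC | intermediate
8 | tert-butyl{[(4S,5Z)-8,8-diethoxy-6-methyloct-5-en-1-yn-4-yl]oxy}dimethylsilane | C#CC[C@H](O[Si](C)(C)C(C)(C)C)/C=C(/C)CC(OCC)OCC | intermediate
9 | 1-[(3Z,5S)-5-(tert-butyldimethylsilyloxy)-1-ethoxy-3-methyloct-3-en-7-yn-1-yl]-2,4,6-trimethylpyridinium triflate | C#CC[C@H](O[Si](C)(C)C(C)(C)C)/C=C(/C)CC(OCC)[n+]1c(C)cc(C)cc1C.[O-]S(=O)(=O)C(F)(F)F | intermediate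
10 | (3Z,5S)-5-(tert-butyldimethylsilyloxy)-3-methyloct-3-en-7-ynal | C#CC[C@H](O[Si](C)(C)C(C)(C)C)/C=C(/C)CC=O | intermediate
11 | 3-[(4-methoxybenzyl)oxy]propanoic acid | COc1ccc(COCCC(=O)O)cc1 | starting material
12 | (4S)-4-benzyl-1,3-oxazolidin-2-one | O=C1N[C@@H](Cc2ccccc2)CO1 | starting material
13 | 3-[(4-methoxybenzyl)oxy]propanoic pivalic anhydride | COc1ccc(COCCC(=O)OC(=O)C(C)(C)C)cc1 | intermediate
14 | (4S)-4-benzyl-3-{3-[(4-methoxybenzyl)oxy]propanoyl}-1,3-oxazolidin-2-one | COc1ccc(COCCC(=O)N2[C@@H](Cc3ccccc3)COC2=O)cc1 | intermediate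
15 | dibutylboron (Z)-enolate of 14 | CCCCB(CCCC)O/C(=C\COCc1ccc(OC)cc1)N1[C@@H](Cc2ccccc2)COC1=O | intermediate
16 | (4S)-4-benzyl-3-[(2S,3R,5Z,7S)-7-(tert-butyldimethylsilyloxy)-3-hydroxy-2-{[(4-methoxybenzyl)oxy]methyl}-5-methyldec-5-en-9-ynoyl]-1,3-oxazolidin-2-one | C#CC[C@H](O[Si](C)(C)C(C)(C)C)/C=C(/C)C[C@@H](O)[C@@H](C(=O)N1[C@@H](Cc2ccccc2)COC1=O)COCc1ccc(OC)cc1 | intermediate
17 | 3-O-triethylsilyl ether of 16 | C#CC[C@H](O[Si](C)(C)C(C)(C)C)/C=C(/C)C[C@@H](O[Si](CC)(CC)CC)[C@@H](C(=O)N1[C@@H](Cc2ccccc2)COC1=O)COCc1ccc(OC)cc1 | intermediate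
18 | (2S,3R,5Z,7S)-7-(tert-butyldimethylsilyloxy)-2-{[(4-methoxybenzyl)oxy]methyl}-5-methyl-3-(triethylsilyloxy)dec-5-en-9-ynoic acid | C#CC[C@H](O[Si](C)(C)C(C)(C)C)/C=C(/C)C[C@@H](O[Si](CC)(CC)CC)[C@@H](C(=O)O)COCc1ccc(OC)cc1 | intermediate
19 | isobutyl carbonic anhydride of 18 | C#CC[C@H](O[Si](C)(C)C(C)(C)C)/C=C(/C)C[C@@H](O[Si](CC)(CC)CC)[C@@H](C(=O)OC(=O)OCC(C)C)COCc1ccc(OC)cc1 | intermediate
20 | (3S,4R,6Z,8S)-8-(tert-butyldimethylsilyloxy)-1-diazo-3-{[(4-methoxybenzyl)oxy]methyl}-6-methyl-4-(triethylsilyloxy)undec-6-en-10-yn-2-one | C#CC[C@H](O[Si](C)(C)C(C)(C)C)/C=C(/C)C[C@@H](O[Si](CC)(CC)CC)[C@@H](C(=O)C=[N+]=[N-])COCc1ccc(OC)cc1 | intermediate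
21 | ketene from 20 (C7 on the former diazo carbon) | C#CC[C@H](O[Si](C)(C)C(C)(C)C)/C=C(/C)C[C@@H](O[Si](CC)(CC)CC)[C@@H](C=C=O)COCc1ccc(OC)cc1 | intermediate
22 | methyl (3S,4R,6Z,8S)-8-(tert-butyldimethylsilyloxy)-3-{[(4-methoxybenzyl)oxy]methyl}-6-methyl-4-(triethylsilyloxy)undec-6-en-10-ynoate | C#CC[C@H](O[Si](C)(C)C(C)(C)C)/C=C(/C)C[C@@H](O[Si](CC)(CC)CC)[C@@H](CC(=O)OC)COCc1ccc(OC)cc1 | intermediate
23 | methyl (3S,4R,6Z,8S)-8-(tert-butyldimethylsilyloxy)-3-(hydroxymethyl)-6-methyl-4-(triethylsilyloxy)undec-6-en-10-ynoate | C#CC[C@H](O[Si](C)(C)C(C)(C)C)/C=C(/C)C[C@@H](O[Si](CC)(CC)CC)[C@@H](CC(=O)OC)CO | intermediate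
24 | methyl (3R,4R,6Z,8S)-8-(tert-butyldimethylsilyloxy)-3-formyl-6-methyl-4-(triethylsilyloxy)undec-6-en-10-ynoate (seco ynal) | C#CC[C@H](O[Si](C)(C)C(C)(C)C)/C=C(/C)C[C@@H](O[Si](CC)(CC)CC)[C@@H](CC(=O)OC)C=O | intermediate
25 | dimethylzinc | C[Zn]C | starting material
26 | methylzinc alkoxide of the ten-membered C6-hydroxy C12-methyl ester (lactone still open) | C[Zn]O[C@@H]1/C=C(\C)C[C@H](O[Si](C)(C)C(C)(C)C)/C=C(/C)C[C@@H](O[Si](CC)(CC)CC)[C@H]1CC(=O)OC | intermediate
27 | (3aS,4R,6Z,8S,10E,11aR)-8-(tert-butyldimethylsilyloxy)-6,10-dimethyl-4-(triethylsilyloxy)-3a,4,5,8,9,11a-hexahydrocyclodeca[b]furan-2(3H)-one | C1C(=O)O[C@@H]2/C=C(\C)C[C@H](O[Si](C)(C)C(C)(C)C)/C=C(/C)C[C@@H](O[Si](CC)(CC)CC)[C@@H]12 | intermediate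
28 | lithium enolate of 27 | C1=C(O[Li])O[C@@H]2/C=C(\C)C[C@H](O[Si](C)(C)C(C)(C)C)/C=C(/C)C[C@@H](O[Si](CC)(CC)CC)[C@@H]12 | intermediate
29 | 3-[(dimethylamino)methyl] derivative of 27 (C3 epimers) | CN(C)CC1C(=O)O[C@@H]2/C=C(\C)C[C@H](O[Si](C)(C)C(C)(C)C)/C=C(/C)C[C@@H](O[Si](CC)(CC)CC)[C@@H]12 | intermediate
30 | trimethylammonium iodide from 29 | C[N+](C)(C)CC1C(=O)O[C@@H]2/C=C(\C)C[C@H](O[Si](C)(C)C(C)(C)C)/C=C(/C)C[C@@H](O[Si](CC)(CC)CC)[C@@H]12.[I-] | intermediate
31 | (3aS,4R,6Z,8S,10E,11aR)-8-(tert-butyldimethylsilyloxy)-6,10-dimethyl-3-methylidene-4-(triethylsilyloxy)-3a,4,5,8,9,11a-hexahydrocyclodeca[b]furan-2(3H)-one | C=C1C(=O)O[C@@H]2/C=C(\C)C[C@H](O[Si](C)(C)C(C)(C)C)/C=C(/C)C[C@@H](O[Si](CC)(CC)CC)[C@@H]12 | intermediate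
32 | (3aR,4R,6Z,8S,10E,11aR)-8-(tert-butyldimethylsilyloxy)-4-hydroxy-6,10-dimethyl-3-methylidene-3a,4,5,8,9,11a-hexahydrocyclodeca[b]furan-2(3H)-one | C=C1C(=O)O[C@@H]2/C=C(\C)C[C@H](O[Si](C)(C)C(C)(C)C)/C=C(/C)C[C@@H](O)[C@@H]12 | intermediate
33 | (2E)-but-2-enal | C/C=C/C=O | starting material
34 | 2,3-dibromobutanal | CC(Br)C(Br)C=O | intermediate
35 | (2Z)-2-bromobut-2-enal | C/C=C(\Br)C=O | intermediate
36 | (2Z)-2-bromobut-2-en-1-ol | C/C=C(\Br)CO | intermediate
37 | {[(2Z)-2-bromobut-2-en-1-yl]oxy}(tert-butyl)dimethylsilane | C/C=C(\Br)CO[Si](C)(C)C(C)(C)C | intermediate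
38 | (2E)-1-(tert-butyldimethylsilyloxy)but-2-en-2-yllithium | C/C=C(\[Li])CO[Si](C)(C)C(C)(C)C | intermediate
39 | (2E)-2-{[(tert-butyldimethylsilyl)oxy]methyl}but-2-en-1-ol | C/C=C(\CO)CO[Si](C)(C)C(C)(C)C | intermediate
40 | [(2R,3R)-2-{[(tert-butyldimethylsilyl)oxy]methyl}-3-methyloxiran-2-yl]methanol | OC[C@]1(CO[Si](C)(C)C(C)(C)C)O[C@@H]1C | intermediate
41 | (2R,3R)-2-{[(tert-butyldimethylsilyl)oxy]methyl}-3-methyloxirane-2-carboxylic acid | OC(=O)[C@]1(CO[Si](C)(C)C(C)(C)C)O[C@@H]1C | intermediate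
42 | mixed anhydride of 41 with 2,4,6-trichlorobenzoic acid | O=C(OC(=O)c1c(Cl)cc(Cl)cc1Cl)[C@]1(CO[Si](C)(C)C(C)(C)C)O[C@@H]1C | intermediate
43 | bis(tert-butyldimethylsilyl) ether of the target (silyl on O2 and on the oxirane hydroxymethyl) | C=C1C(=O)O[C@@H]2/C=C(\C)C[C@H](O[Si](C)(C)C(C)(C)C)/C=C(/C)C[C@@H](OC(=O)[C@]3(CO[Si](C)(C)C(C)(C)C)O[C@@H]3C)[C@@H]12 | intermediate
44 | (3aR,4R,6Z,8S,10E,11aR)-8-hydroxy-6,10-dimethyl-3-methylidene-2-oxo-2,3,3a,4,5,8,9,11a-octahydrocyclodeca[b]furan-4-yl (2R,3R)-2-(hydroxymethyl)-3-methyloxirane-2-carboxylate | C=C1C(=O)O[C@@H]2/C=C(\C)C[C@H](O)/C=C(/C)C[C@@H](OC(=O)[C@]3(CO)O[C@@H]3C)[C@@H]12 | target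

**Step count and risks**
Total step count: 27. Longest linear sequence: 20 steps (1–7, 9–19, 26, 27).

Steps most likely to fail:

1. Step 16 (the step that goes beyond known chemistry). The endo oxidative cyclisation may not compete at ten-membered ring size, so alkyne oligomerisation, intermolecular coupling, 9-exo closure at C4 or direct methyl transfer to the aldehyde could take over; the aldehyde face may also be poorly discriminated. The fallback uses known chemistry; it sets out from 22 and comes back at 27. Zirconium-catalysed carboalumination–iodination of the alkyne (Me3Al, Cp2ZrCl2, CH2Cl2; then I2) should give methyl (3S,4R,6Z,8S,10E)-8-(tert-butyldimethylsilyloxy)-11-iodo-3-{[(4-methoxybenzyl)oxy]methyl}-6,10-dimethyl-4-(triethylsilyloxy)undeca-6,10-dienoate F1, in which C15 comes from Me3Al by syn addition. DDQ would free the corresponding primary alcohol F2 and Dess–Martin periodinane would give the iodo aldehyde F3. An intramolecular Nozaki–Hiyama–Kishi reaction (CrCl2, NiCl2 cat., DMSO/THF, high dilution) would form C5–C6 and give the ten-membered hydroxy ester F4, which PPTS closes to 27.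

2. Step 14. The γ-hydroxy ester 23 may lactonise onto C12 during cleavage of the 4-methoxybenzyl ether or on handling, before it can be oxidised. The fallback sets out from 23 and comes back at 24, and never handles the free alcohol. 23 is deliberately closed (PPTS, CH2Cl2) to the γ-lactone F5; LiOH opens it to the lithium hydroxy carboxylate F6; TESCl/imidazole silylates both oxygens to the silyl ester silyl ether F7; aqueous work-up cleaves the silyl ester to the acid F8; TMSCHN2 gives the methyl ester with a primary triethylsilyl ether F9. Swern conditions (oxalyl chloride, DMSO, −78 to −40 °C; Et3N) oxidise the primary triethylsilyl ether of F9 directly to 24, while the secondary silyl ethers stay.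

3. Step 24. Epoxidation may be slow and poorly enantioselective, because the methyl group is cis to the reacting carbinol arm (the least favourable pattern for the titanium–tartrate catalyst) and the other arm is bulky. The fallback sets out from 39 and comes back at 40, and exchanges the roles of the two arms. 4-Methoxybenzyl trichloroacetimidate/CSA protects the free arm to give tert-butyl{[(2E)-2-{[(4-methoxybenzyl)oxy]methyl}but-2-en-1-yl]oxy}dimethylsilane F10. Bu4NF then frees the other arm to give (2Z)-2-{[(4-methoxybenzyl)oxy]methyl}but-2-en-1-ol F11, whose carbinol is trans to methyl. Katsuki–Sharpless epoxidation with D-(−)-diethyl tartrate (the opposite tartrate, because the same alkene face is now reached from the other arm) should give [(2S,3R)-2-{[(4-methoxybenzyl)oxy]methyl}-3-methyloxiran-2-yl]methanol F12. TBSCl/imidazole gives the silyl ether F13, and DDQ removes the 4-methoxybenzyl group to return 40.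

**Further compounds**
F1 | step 16 | methyl (3S,4R,6Z,8S,10E)-8-(tert-butyldimethylsilyloxy)-11-iodo-3-{[(4-methoxybenzyl)oxy]methyl}-6,10-dimethyl-4-(triethylsilyloxy)undeca-6,10-dienoate | I/C=C(\C)C[C@H](O[Si](C)(C)C(C)(C)C)/C=C(/C)C[C@@H](O[Si](CC)(CC)CC)[C@@H](CC(=O)OC)COCc1ccc(OC)cc1
F2 | step 16 | 3-(hydroxymethyl) analogue of F1 | I/C=C(\C)C[C@H](O[Si](C)(C)C(C)(C)C)/C=C(/C)C[C@@H](O[Si](CC)(CC)CC)[C@@H](CC(=O)OC)CO
F3 | step 16 | 3-formyl analogue of F1 | I/C=C(\C)C[C@H](O[Si](C)(C)C(C)(C)C)/C=C(/C)C[C@@H](O[Si](CC)(CC)CC)[C@@H](CC(=O)OC)C=O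
F4 | step 16 | ten-membered C6-hydroxy C12-methyl ester (free alcohol of 26) | O[C@@H]1/C=C(\C)C[C@H](O[Si](C)(C)C(C)(C)C)/C=C(/C)C[C@@H](O[Si](CC)(CC)CC)[C@H]1CC(=O)OC
F5 | step 14 | γ-lactone of 23 (O6 on C12) | C#CC[C@H](O[Si](C)(C)C(C)(C)C)/C=C(/C)C[C@@H](O[Si](CC)(CC)CC)[C@H]1CC(=O)OC1
F6 | step 14 | lithium carboxylate of the hydroxy acid from F5 | C#CC[C@H](O[Si](C)(C)C(C)(C)C)/C=C(/C)C[C@@H](O[Si](CC)(CC)CC)[C@@H](CC(=O)[O-])CO.[Li+]
F7 | step 14 | triethylsilyl ester triethylsilyl ether of the hydroxy acid | C#CC[C@H](O[Si](C)(C)C(C)(C)C)/C=C(/C)C[C@@H](O[Si](CC)(CC)CC)[C@@H](CC(=O)O[Si](CC)(CC)CC)CO[Si](CC)(CC)CC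
F8 | step 14 | acid with primary triethylsilyl ether at O6 | C#CC[C@H](O[Si](C)(C)C(C)(C)C)/C=C(/C)C[C@@H](O[Si](CC)(CC)CC)[C@@H](CC(=O)O)CO[Si](CC)(CC)CC
F9 | step 14 | methyl ester with primary triethylsilyl ether at O6 | C#CC[C@H](O[Si](C)(C)C(C)(C)C)/C=C(/C)C[C@@H](O[Si](CC)(CC)CC)[C@@H](CC(=O)OC)CO[Si](CC)(CC)CC
F10 | step 24 | tert-butyl{[(2E)-2-{[(4-methoxybenzyl)oxy]methyl}but-2-en-1-yl]oxy}dimethylsilane | C/C=C(\COCc1ccc(OC)cc1)CO[Si](C)(C)C(C)(C)C
F11 | step 24 | (2Z)-2-{[(4-methoxybenzyl)oxy]methyl}but-2-en-1-ol | C/C=C(\COCc1ccc(OC)cc1)CO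
F12 | step 24 | [(2S,3R)-2-{[(4-methoxybenzyl)oxy]methyl}-3-methyloxiran-2-yl]methanol | COc1ccc(COC[C@]2(CO)O[C@@H]2C)cc1
F13 | step 24 | tert-butyl{[(2R,3R)-2-{[(4-methoxybenzyl)oxy]methyl}-3-methyloxiran-2-yl]methoxy}dimethylsilane | COc1ccc(COC[C@]2(CO[Si](C)(C)C(C)(C)C)O[C@@H]2C)cc1
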